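**Strategy.** Everything rests on cutting ring B (C5–C6–C7–C8–C9–C10) at C8: the C9 carbinol sits between quaternary C10 and methyl-bearing C8, so C8 and its methyl are fed as one carbon into the cyclopentanone of (S)-Hajos–Parrish ketone, which already holds C10 with its methyl, the C9 carbonyl, C7, C6 and ring A as an enone. One Sc(OTf)3-catalysed diazoethane insertion between C9 and C7 enlarges this five-membered ring to ring B and places C17. The resulting 9-ketone is hindered enough to pass unprotected through ring A elaboration, then accepts a vinyl group, and a B-alkyl Suzuki coupling with 4-bromofuran-2(5H)-one completes the butenolide side chain.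

Key step: step 1

Remarks on the chemistry:
- Locants are those of the labdane skeleton of the target (ring A: C1–C5, C10; ring B: C5–C10; C11, C12 side chain; C13–C16 lactone; C17 on C8; C18, C19 on C4; C20 on C10). β is the face of the C10 methyl group.
- Assumption: diazoethane is not sold. It is used as a freshly prepared ethereal solution from commercial N-ethyl-N-nitrosourea (aq. KOH, Et2O, 0 °C), which counts as reagent preparation and not as a step.
- Assumption: the C9 configuration in step 5 rests on the equatorial-entry preference expected for 2,2,6-trisubstituted cyclohexanones. It is not secured by a close precedent and is covered by a fallback.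

Step 1
Reactants: 1 (S)-Hajos–Parrish ketone, (7aS)-7a-methyl-2,3,7,7a-tetrahydro-1H-indene-1,5(6H)-dione
Product: 2 (2R,8aS)-2,8a-dimethyl-3,4,8,8a-tetrahydronaphthalene-1,6(2H,7H)-dione (8α,10β-dimethyl-Δ4-octalin-3,9-dione)
Conditions: CH3CHN2 (Et2O solution, 2 equiv, slow addition), Sc(OTf)3 (10 mol%), toluene/CH2Cl2, −78 → −40 °C; then DBU (0.1 equiv), CH2Cl2, rt
Reagents that add atoms: diazoethane, CC=[N+]=[N-]
Why: Sc(OTf)3 activates the saturated C9 carbonyl, the carbon of diazoethane adds to it to give a β-diazonium alkoxide, and the C9–C7 bond migrates to that carbon as N2 leaves, so that the diazo carbon becomes C8 (with C17) between C9 and C7. The closest known reaction type is the Lewis-acid-catalysed diazoalkane–ketone homologation (Büchner–Curtius–Schlotterbeck reaction, Tiffeneau–Demjanov-type ring enlargement), the same event as the D-homoannulation of 17-oxo steroids. Ring B is closed by this 1,2-alkyl shift, that is by one-carbon ring enlargement of the five-membered ring (bonds C9–C8 and C8–C7 formed, C9–C7 broken), not by an exo or endo cyclisation. The new stereocentre C8 is α to the 9-ketone and is set under thermodynamic control (DBU), the methyl group taking the pseudo-equatorial 8α position anti to the axial C10 methyl group, while C10 itself is not touched. The step needs chemoselectivity for the saturated ketone over the enone (the vinylogous carbonyl is far less electrophilic and its β,β-disubstituted C=C is a poor dipolarophile at −78 °C), regioselectivity for migration of the CH2 carbon C7 instead of quaternary C10 (in the diazonium alkoxide the substituted diazo carbon turns away from the quaternary flank, which puts C7 anti to the leaving N2), and a single insertion (the product ketone lies between quaternary C10 and tertiary C8 and no longer adds the reagent).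

Step 2
Reactants: 2 8α,10β-dimethyl-Δ4-octalin-3,9-dione
Product: 3 4,4,8α,10β-tetramethyl-Δ5-octalin-3,9-dione, (2R,8aS)-2,5,5,8a-tetramethyl-3,7,8,8a-tetrahydronaphthalene-1,6(2H,5H)-dione
Conditions: KOtBu (2.3 equiv), t-BuOH/THF, 0 °C; MeI (2.5 equiv, slow addition), 0 °C → rt
Reagents that add atoms: iodomethane, CI
Why: Deconjugative α,α-dimethylation of the Δ4-3-ketone through its extended potassium dienolate should put both methyl groups on C4 and move the double bond to C5=C6, while the 9-ketone, whose only enolate is tetrasubstituted and flanked by quaternary C10, should not be alkylated and its C8 centre should stay at the equatorial 8α-methyl equilibrium position.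

Step 3
Reactants: 3 4,4,8α,10β-tetramethyl-Δ5-octalin-3,9-dione
Product: 4 3β-hydroxy-4,4,8α,10β-tetramethyl-Δ5-octalin-9-one
Conditions: NaBH4 (1 equiv), MeOH/CH2Cl2, −20 → 0 °C
Reagents that add atoms: none
Why: Chemoselective borohydride reduction should touch only the C3 carbonyl (one quaternary flank) and not the C9 carbonyl (quaternary C10 on one side, C8–CH3 on the other), hydride entering axially from the α face as in 4,4-dimethyl-3-oxo steroids to give the equatorial 3β-alcohol.

Step 4
Reactants: 4 3β-hydroxy-4,4,8α,10β-tetramethyl-Δ5-octalin-9-one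
Product: 5 3β-hydroxy-4,4,8α,10β-tetramethyl-trans-decalin-9-one (5α-H)
Conditions: H2 (4 atm), 10% Pd/C, EtOAc, rt
Reagents that add atoms: none
Why: Heterogeneous hydrogenation should deliver hydrogen to C5=C6 from the α face, opposite the axial C10 and 4β methyl groups, which gives the trans ring fusion (5α-H) as is known for 4,4,10-trimethyl-Δ5-octalins.

Step 5
Reactants: 5 3β-hydroxy-4,4,8α,10β-tetramethyl-trans-decalin-9-one
Product: 6 13,14,15,16-tetranorlabd-11-ene-3β,9α-diol (9β-vinyl, 8α-methyl)
Conditions: CH2=CHMgBr (4 equiv), LaCl3·2LiCl (0.3 equiv), THF, −20 → 0 °C; aq. NH4Cl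
Reagents that add atoms: vinylmagnesium bromide, C=C[Mg]Br
Why: Lanthanum-promoted 1,2-addition of the vinyl Grignard reagent (LaCl3·2LiCl suppresses enolisation at C8) to the hindered 9-ketone should proceed by equatorial entry from the β face, trans to the equatorial C8 methyl group as expected for 2,2,6-trisubstituted cyclohexanones, which leaves the hydroxyl axial (9α) and the vinyl group equatorial (9β).

Step 6
Reactants: 6 13,14,15,16-tetranorlabd-11-ene-3β,9α-diol
Product: 7 3β-acetoxy-13,14,15,16-tetranorlabd-11-en-9α-ol
Conditions: Ac2O, pyridine, DMAP (cat.), CH2Cl2, rt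
Reagents that add atoms: acetic anhydride, CC(=O)OC(C)=O
Why: DMAP-catalysed acylation should esterify only the secondary equatorial 3β-hydroxyl, because the tertiary axial 9α-hydroxyl between C10 and C8 is too hindered to react.

Step 7
Reactants: 7 3β-acetoxy-13,14,15,16-tetranorlabd-11-en-9α-ol; 8 4-bromofuran-2(5H)-one
Product: 10 3β-acetoxy-9α-hydroxylabd-13-en-15,16-olide (target CNP0578261.2), via alkylborane 9 (not isolated)
Conditions: 9-BBN dimer (1.3 equiv), THF, 0 → 50 °C; then 8, PdCl2(dppf) (5 mol%), AsPh3 (10 mol%), 3 M aq. K3PO4, DMF, rt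
Reagents that add atoms: 9-borabicyclo[3.3.1]nonane (9-BBN), B1C2CCCC1CCC2 (its boron stays only in 9)
Why: Anti-Markovnikov hydroboration of the monosubstituted vinyl group by 9-BBN, followed by B-alkyl Suzuki–Miyaura coupling of the primary alkylborane with the β-bromobutenolide under mild phosphate conditions, should form the C12–C13 bond without touching the acetate, the lactone or any stereocentre.

**Compound list**

1 | (S)-Hajos–Parrish ketone, (7aS)-7a-methyl-2,3,7,7a-tetrahydro-1H-indene-1,5(6H)-dione | C[C@]12CCC(=O)C=C1CCC2=O | starting material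
2 | (2R,8aS)-2,8a-dimethyl-3,4,8,8a-tetrahydronaphthalene-1,6(2H,7H)-dione (8α,10β-dimethyl-Δ4-octalin-3,9-dione) | O=C1CC[C@@]2(C)C(=C1)CC[C@@H](C)C2=O | intermediate
3 | 4,4,8α,10β-tetramethyl-Δ5-octalin-3,9-dione | O=C1CC[C@@]2(C)C(=CC[C@@H](C)C2=O)C1(C)C | intermediate
4 | 3β-hydroxy-4,4,8α,10β-tetramethyl-Δ5-octalin-9-one | O[C@H]1CC[C@@]2(C)C(=CC[C@@H](C)C2=O)C1(C)C | intermediate
5 | 3β-hydroxy-4,4,8α,10β-tetramethyl-trans-decalin-9-one (5α-H) | O[C@H]1CC[C@@]2(C)[C@@H](CC[C@@H](C)C2=O)C1(C)C | intermediate
6 | 13,14,15,16-tetranorlabd-11-ene-3β,9α-diol (9β-vinyl) | O[C@H]1CC[C@@]2(C)[C@@H](CC[C@@H](C)[C@]2(O)C=C)C1(C)C | intermediate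
7 | 3β-acetoxy-13,14,15,16-tetranorlabd-11-en-9α-ol | CC(=O)O[C@H]1CC[C@@]2(C)[C@@H](CC[C@@H](C)[C@]2(O)C=C)C1(C)C | intermediate
8 | 4-bromofuran-2(5H)-one | BrC1=CC(=O)OC1 | starting material
9 | alkylborane, 3β-acetoxy-12-(9-borabicyclo[3.3.1]nonan-9-yl)-13,14,15,16-tetranorlabdan-9α-ol | CC(=O)O[C@H]1CC[C@@]2(C)[C@@H](CC[C@@H](C)[C@]2(O)CCB2C3CCCC2CCC3)C1(C)C | intermediate (not isolated)
10 | 3β-acetoxy-9α-hydroxylabd-13-en-15,16-olide, the 4-substituted furan-2(5H)-one (CNP0578261.2) | CC(=O)O[C@H]1CC[C@@]2(C)[C@@H](CC[C@@H](C)[C@]2(O)CCC2=CC(=O)OC2)C1(C)C | target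

Total step count: 7. Longest linear sequence: 7 steps (from 1).

**Steps most likely to fail**

Step 1. Addition of the unstabilised diazoalkane to the neopentylic carbonyl may be slower than its consumption by dipolar cycloaddition at the enone or by acid-induced decomposition, and some migration of C10 may intrude. The fallback sets out from 1 and keeps the ring enlargement but uses a stabilised diazo ester, with the methyl group brought in by enolate alkylation. Ethyl diazoacetate with BF3·OEt2 in CH2Cl2 at 0 °C should give, by the same CH2 migration, the ring-enlarged β-keto ester ethyl (8aS)-8a-methyl-1,6-dioxo-1,2,3,4,6,7,8,8a-octahydronaphthalene-2-carboxylate F1. K2CO3 and MeI in acetone should methylate its doubly activated C8 to the 2-methyl keto ester F2. Krapcho dealkoxycarbonylation (LiCl, wet DMSO, 150 °C) with equilibration at C8 comes back to the route at 2.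

Step 5. The basic organometallic may enolise the ketone at C8 instead of adding, or may enter from the α face and give the C9 epimer. The fallback sets out from 5 and makes the C9–O bond with an electrophile, so that the configuration is decided in an epoxidation. Wittig methylenation (Ph3PCH3Br, KOtBu, toluene, 90 °C) should give the exocyclic alkene 3β-hydroxy-4,4,8α,10β-tetramethyl-9-methylene-trans-decalin F4. mCPBA (NaHCO3, CH2Cl2, 0 °C) should approach anti to the axial C10 methyl group and give the 9α,11-epoxide F5. Excess dimethylsulfonium methylide (Me3SI, n-BuLi, THF, −10 °C → rt) should open the epoxide at C11 and eliminate dimethyl sulfide, which comes back to the route at 6.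

Step 2. Excess base and MeI may methylate C8 or C2 as well, and alkoxide may open the vinylogous 1,3-diketone by retro-Claisen cleavage. The fallback sets out from 1 and uses the ester as a removable blocking group at C8. It proceeds through F1 to the 2-methyl keto ester F2 as described for step 1; in F2 the C9 carbonyl has no α-hydrogen left. KOtBu and MeI in t-BuOH should then dimethylate C4 cleanly to the tetramethyl keto ester ethyl (8aS)-2,5,5,8a-tetramethyl-1,6-dioxo-1,2,3,5,6,7,8,8a-octahydronaphthalene-2-carboxylate F3. Krapcho dealkoxycarbonylation (LiCl, wet DMSO, 150 °C) with equilibration at C8 comes back to the route at 3.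

**Further compounds**

F1 | step 1 | ethyl (8aS)-8a-methyl-1,6-dioxo-1,2,3,4,6,7,8,8a-octahydronaphthalene-2-carboxylate (C8 enolisable, unassigned) | O=C1CC[C@@]2(C)C(=C1)CCC(C(=O)OCC)C2=O
F2 | step 1 | ethyl (8aS)-2,8a-dimethyl-1,6-dioxo-1,2,3,4,6,7,8,8a-octahydronaphthalene-2-carboxylate (C8 unassigned) | O=C1CC[C@@]2(C)C(=C1)CCC(C)(C(=O)OCC)C2=O
F3 | step 2 | ethyl (8aS)-2,5,5,8a-tetramethyl-1,6-dioxo-1,2,3,5,6,7,8,8a-octahydronaphthalene-2-carboxylate (C8 unassigned) | O=C1CC[C@@]2(C)C(=CCC(C)(C(=O)OCC)C2=O)C1(C)C
F4 | step 5 | 3β-hydroxy-4,4,8α,10β-tetramethyl-9-methylene-trans-decalin | O[C@H]1CC[C@@]2(C)[C@@H](CC[C@@H](C)C2=C)C1(C)C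
F5 | step 5 | 9α,11-epoxide of F4 (spiro-oxirane at C9, oxygen α) | O[C@H]1CC[C@@]2(C)[C@@H](CC[C@@H](C)[C@]23CO3)C1(C)C
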